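**Assumption:** the SMILES is read as (3R) in the vestitol-type half and (3R,4S), i.e. 3,4-trans, in the 4-arylisoflavan half; compounds 1, 6 and 13, Koser's reagent PhI(OH)OTs and iodosylbenzene are bought.

## Retrosynthetic overview

1. Target ⇐ its tripivalate by one hydride deprotection; pivalates deactivate every aromatic ring that must not react in the coupling.
2. Inter-unit C4–C5' bond ⇐ trans-selective Friedel–Crafts alkylation of 7-O-pivaloyl-(R)-vestitol (C5', para to its free OH) by the C4 cation of a (3R,4R)-cis-isoflavan-4-ol.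
3. Stereocentres ⇐ two transfer hydrogenations with dynamic kinetic resolution of racemic isoflavanones, same (R,R) catalyst; the lower C4 is then relayed from C3 in the coupling.
4. Key disconnection, used twice: C3–aryl bond of each isoflavanone ⇐ enolonium (trivalent-iodine enolate, an α-keto cation equivalent) of one common chroman-4-one + an electron-rich arene, joining two normally nucleophilic carbons; the enolonium is made with a tosyloxy iodane for the first arene and as its tetrafluoroborate for the second, less nucleophilic arene.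
5. Ring order: no ring is built; both pyran rings come preformed in 7-hydroxychroman-4-one and the other three benzene rings are bought; bonds are made in the order C3–aryl (twice), then C4–C5'.

## Route

Step 1
Reactants: 1 7-hydroxychroman-4-one; 2 pivaloyl chloride
Product: 3 4-oxochroman-7-yl pivalate
Conditions: PivCl, Et3N, 4-(dimethylamino)pyridine (5 mol%), CH2Cl2, 0 °C → rt
Reagents that add atoms: pivaloyl chloride (2), CC(C)(C)C(=O)Cl
Why: Nucleophilic-catalysed O-acylation of the phenol gives an ester that survives every later step and makes ring A a poor Friedel–Crafts nucleophile.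

Step 2
Reactants: 3 4-oxochroman-7-yl pivalate; 4 trimethylsilyl trifluoromethanesulfonate
Product: 5 4-(trimethylsilyloxy)-2H-chromen-7-yl pivalate
Conditions: TMSOTf, Et3N, CH2Cl2, 0 °C; pentane trituration, filtration, used crude
Reagents that add atoms: trimethylsilyl trifluoromethanesulfonate (4), C[Si](C)(C)OS(=O)(=O)C(F)(F)F
Why: Soft enolisation (silyl enol ether formation) is regiospecific because the aryl ketone can enolise only toward C3.

Step 3
Reactants: 6 4-bromo-3-methoxyphenol; 7 benzyl bromide
Product: 8 4-(benzyloxy)-1-bromo-2-methoxybenzene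
Conditions: BnBr, K2CO3, DMF, rt
Reagents that add atoms: benzyl bromide (7), BrCc1ccccc1
Why: Williamson ether synthesis masks the phenol, and the bromine blocks the carbon para to OBn so that only the carbon para to OMe and ortho to OBn remains open and doubly activated.

Step 4
Reactants: 5 4-(trimethylsilyloxy)-2H-chromen-7-yl pivalate; 8 4-(benzyloxy)-1-bromo-2-methoxybenzene
Product: 10 (±)-3-[2-(benzyloxy)-5-bromo-4-methoxyphenyl]-4-oxochroman-7-yl pivalate, via O-iodanyl enolonium 9 (not isolated)
Conditions: PhI(OH)OTs (1.5 equiv), BF3·OEt2 (1.5 equiv, activator), CH2Cl2, −78 °C, then 5, 10 min; then 8 (3 equiv), −78 → −20 °C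
Reagents that add atoms: none
Why: Proposed new method: PhI(OH)OTs/BF3·OEt2 turns the silyl enol ether into the O-bound trivalent-iodine enolate 9, whose C3 is electrophilic, and arene 8 attacks it in a Friedel–Crafts sense at its only unblocked doubly activated carbon with loss of PhI, so two normally nucleophilic carbons are joined; the closest known reaction type is the umpolung α-arylation of ketone-derived enolonium species with indoles, pyrroles and allylsilanes, and the new C3 centre is racemic and deliberately left labile.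

Step 5
Reactants: 10 (±)-3-[2-(benzyloxy)-5-bromo-4-methoxyphenyl]-4-oxochroman-7-yl pivalate
Product: 11 (3R,4R)-3-[2-(benzyloxy)-5-bromo-4-methoxyphenyl]-4-hydroxychroman-7-yl pivalate (3,4-cis)
Conditions: RuCl[(R,R)-TsDPEN](p-cymene) (2 mol%; TsDPEN = N-tosyl-1,2-diphenylethane-1,2-diamine), HCO2H/Et3N (5:2), EtOAc, 40 °C
Reagents that add atoms: none
Why: Noyori-type asymmetric transfer hydrogenation with dynamic kinetic resolution: Et3N racemises C3 through the enol faster than reduction, the (R,R) catalyst gives the (4R) carbinol (as it gives (R)-chroman-4-ol) and reduces only the epimer whose aryl group lies anti to the incoming hydride, setting (3R,4R)-cis.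

Step 6
Reactants: 11 (3R,4R)-3-[2-(benzyloxy)-5-bromo-4-methoxyphenyl]-4-hydroxychroman-7-yl pivalate
Product: 12 (3R)-3-(2-hydroxy-4-methoxyphenyl)chroman-7-yl pivalate [7-O-pivaloyl-(R)-vestitol]
Conditions: H2 (3 bar), Pd/C (10 wt% Pd), EtOAc/AcOH (4:1), rt
Reagents that add atoms: none
Why: One catalytic hydrogenolysis removes the benzylic C4–OH, the benzyl ether and the aryl bromide (the HBr released speeds the benzylic C–O cleavage), which frees C5' and the ortho phenol while C3 is untouched and stays (R).

Step 7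
Reactants: 13 2,6-dimethoxyphenol; 2 pivaloyl chloride
Product: 14 2,6-dimethoxyphenyl pivalate
Conditions: PivCl, Et3N, 4-(dimethylamino)pyridine (10 mol%), CH2Cl2, rt
Reagents that add atoms: pivaloyl chloride (2), CC(C)(C)C(=O)Cl
Why: O-Acylation switches off the para-directing phenol, so the symmetric arene can only react at C3/C5 (ortho to one OMe, para to the other), the position needed for the lower B ring.

Step 8
Reactants: 5 4-(trimethylsilyloxy)-2H-chromen-7-yl pivalate; 14 2,6-dimethoxyphenyl pivalate
Product: 16 (±)-3-[2,4-dimethoxy-3-(pivaloyloxy)phenyl]-4-oxochroman-7-yl pivalate, via O-iodonio enolate tetrafluoroborate 15 (not isolated)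
Conditions: PhIO (1.2 equiv), HBF4·OMe2 (1.2 equiv, returned on rearomatisation), CH2Cl2, −78 °C → rt → −78 °C; then 5 dropwise, −78 °C, 30 min; then 14 (4 equiv), −78 → 0 °C
Reagents that add atoms: none
Why: Proposed new method: iodosylbenzene and HBF4·OMe2 give [PhI(OH)]BF4, which converts 5 into the iodonium enolate 15 that carries only the non-nucleophilic BF4 counter-ion (no tosylate or acetate can be transferred to C3), and arene 14, the weaker of the two arene partners because its ortho methoxy group is twisted out of conjugation by the neighbouring pivalate, attacks the electrophilic C3 through either of its two equivalent activated carbons with loss of PhI; the closest known reaction type is C–C bond formation between the iodosylbenzene–HBF4 adducts of silyl enol ethers and simple alkenes or silyl enol ethers, which are π-nucleophiles no stronger than 14, and the C3 centre is formed racemic.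

Step 9
Reactants: 16 (±)-3-[2,4-dimethoxy-3-(pivaloyloxy)phenyl]-4-oxochroman-7-yl pivalate
Product: 17 (3R,4R)-3-[2,4-dimethoxy-3-(pivaloyloxy)phenyl]-4-hydroxychroman-7-yl pivalate (3,4-cis)
Conditions: RuCl[(R,R)-TsDPEN](p-cymene) (2 mol%), HCO2H/Et3N (5:2), EtOAc, 40 °C
Reagents that add atoms: none
Why: The same asymmetric transfer hydrogenation with dynamic kinetic resolution as in step 5 sets (3R,4R)-cis, and the hindered aryl pivalates are inert to the formate buffer.

Step 10
Reactants: 17 (3R,4R)-3-[2,4-dimethoxy-3-(pivaloyloxy)phenyl]-4-hydroxychroman-7-yl pivalate; 12 (3R)-3-(2-hydroxy-4-methoxyphenyl)chroman-7-yl pivalate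
Product: 19 (3R,4S)-3-[2,4-dimethoxy-3-(pivaloyloxy)phenyl]-4-{4-hydroxy-2-methoxy-5-[(3R)-7-(pivaloyloxy)chroman-3-yl]phenyl}chroman-7-yl pivalate, via C4 benzylic cation 18 (not isolated)
Conditions: 12 (2 equiv), BF3·OEt2 (20 mol%), CH2Cl2, −40 → 0 °C
Reagents that add atoms: none
Why: SN1 Friedel–Crafts alkylation: the acid ionises C4–OH to the O1-stabilised cation 18, the only resorcinol-type activated carbon present is C5' of 12 (para to the free OH, ortho to OMe, while the esterified rings are deactivated), and it adds anti to the C3 aryl group to give the 3,4-trans (3R,4S) arrangement with C3 unchanged.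

Step 11
Reactants: 19 (3R,4S)-3-[2,4-dimethoxy-3-(pivaloyloxy)phenyl]-4-{4-hydroxy-2-methoxy-5-[(3R)-7-(pivaloyloxy)chroman-3-yl]phenyl}chroman-7-yl pivalate
Product: 20 (3R,4S)-3-(3-hydroxy-2,4-dimethoxyphenyl)-4-{4-hydroxy-5-[(3R)-7-hydroxychroman-3-yl]-2-methoxyphenyl}chroman-7-ol (target)
Conditions: LiAlH4 (6 equiv), THF, 0 °C → rt; then 1 M HCl, 0 °C
Reagents that add atoms: none
Why: Hydride reduction of the three aryl esters releases the phenols under non-oxidising conditions that the electron-rich polyphenol tolerates, and no stereocentre is involved.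

## Compound list

1 | 7-hydroxychroman-4-one | O=C1CCOc2cc(O)ccc12 | starting material
2 | pivaloyl chloride | CC(C)(C)C(=O)Cl | starting material
3 | 4-oxochroman-7-yl pivalate | CC(C)(C)C(=O)Oc1ccc2C(=O)CCOc2c1 | intermediate
4 | trimethylsilyl trifluoromethanesulfonate | C[Si](C)(C)OS(=O)(=O)C(F)(F)F | starting material
5 | 4-(trimethylsilyloxy)-2H-chromen-7-yl pivalate | CC(C)(C)C(=O)Oc1ccc2C(O[Si](C)(C)C)=CCOc2c1 | intermediate
6 | 4-bromo-3-methoxyphenol | COc1cc(O)ccc1Br | starting material
7 | benzyl bromide | BrCc1ccccc1 | starting material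
8 | 4-(benzyloxy)-1-bromo-2-methoxybenzene | COc1cc(OCc2ccccc2)ccc1Br | intermediate
9 | 4-{[phenyl(tosyloxy)-λ3-iodanyl]oxy}-2H-chromen-7-yl pivalate (enolonium, BF3-activated) | CC(C)(C)C(=O)Oc1ccc2C(O[I](c3ccccc3)OS(=O)(=O)c3ccc(C)cc3)=CCOc2c1 | intermediate
10 | (±)-3-[2-(benzyloxy)-5-bromo-4-methoxyphenyl]-4-oxochroman-7-yl pivalate | CC(C)(C)C(=O)Oc1ccc2C(=O)C(COc2c1)c1cc(Br)c(OC)cc1OCc1ccccc1 | intermediate
11 | (3R,4R)-3-[2-(benzyloxy)-5-bromo-4-methoxyphenyl]-4-hydroxychroman-7-yl pivalate (cis) | CC(C)(C)C(=O)Oc1ccc2c(c1)OC[C@H]([C@H]2O)c1cc(Br)c(OC)cc1OCc1ccccc1 | intermediate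
12 | (3R)-3-(2-hydroxy-4-methoxyphenyl)chroman-7-yl pivalate | CC(C)(C)C(=O)Oc1ccc2c(c1)OC[C@H](C2)c1ccc(OC)cc1O | intermediate
13 | 2,6-dimethoxyphenol | COc1cccc(OC)c1O | starting material
14 | 2,6-dimethoxyphenyl pivalate | COc1cccc(OC)c1OC(=O)C(C)(C)C | intermediate
15 | phenyl{[7-(pivaloyloxy)-2H-chromen-4-yl]oxy}iodonium tetrafluoroborate (O-iodonio enolate, drawn O-bound) | CC(C)(C)C(=O)Oc1ccc2C(O[I+]c3ccccc3)=CCOc2c1.F[B-](F)(F)F | intermediate
16 | (±)-3-[2,4-dimethoxy-3-(pivaloyloxy)phenyl]-4-oxochroman-7-yl pivalate | CC(C)(C)C(=O)Oc1ccc2C(=O)C(COc2c1)c1ccc(OC)c(OC(=O)C(C)(C)C)c1OC | intermediate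
17 | (3R,4R)-3-[2,4-dimethoxy-3-(pivaloyloxy)phenyl]-4-hydroxychroman-7-yl pivalate (cis) | CC(C)(C)C(=O)Oc1ccc2c(c1)OC[C@H]([C@H]2O)c1ccc(OC)c(OC(=O)C(C)(C)C)c1OC | intermediate
18 | (3R)-3-[2,4-dimethoxy-3-(pivaloyloxy)phenyl]-7-(pivaloyloxy)chroman-4-ylium (C4 benzylic cation) | CC(C)(C)C(=O)Oc1ccc2c(c1)OC[C@H]([CH+]2)c1ccc(OC)c(OC(=O)C(C)(C)C)c1OC | intermediate
19 | (3R,4S)-3-[2,4-dimethoxy-3-(pivaloyloxy)phenyl]-4-{4-hydroxy-2-methoxy-5-[(3R)-7-(pivaloyloxy)chroman-3-yl]phenyl}chroman-7-yl pivalate | COc1cc(O)c([C@@H]2COc3cc(OC(=O)C(C)(C)C)ccc3C2)cc1[C@@H]1c2ccc(OC(=O)C(C)(C)C)cc2OC[C@H]1c1ccc(OC)c(OC(=O)C(C)(C)C)c1OC | intermediate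
20 | (3R,4S)-3-(3-hydroxy-2,4-dimethoxyphenyl)-4-{4-hydroxy-5-[(3R)-7-hydroxychroman-3-yl]-2-methoxyphenyl}chroman-7-ol | COc1cc(O)c([C@@H]2COc3cc(O)ccc3C2)cc1[C@@H]1c2ccc(O)cc2OC[C@H]1c1ccc(OC)c(O)c1OC | target

## Step count and risks

Total steps: 11. Longest linear sequence: 7 (steps 1, 2, 4, 5, 6, 10, 11).

**Step 8 (most at risk).** Arene 14 is only moderately nucleophilic, and the iodonium enolate may instead lose a C2 hydrogen to give the chromone or couple with unreacted 5. Fallback, setting out from 14 and 3 and coming back at 16: N-bromosuccinimide in MeCN brominates 14 at its activated carbon to 3-bromo-2,6-dimethoxyphenyl pivalate F5. The bond is then made with normal polarity by palladium-catalysed arylation of the enolate of 3 with F5 [Pd(OAc)2, P(t-Bu)3·HBF4, K3PO4, toluene, 90 °C], which gives 16 directly.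

**Step 4.** The enolonium chemistry can fail here too, through chromone formation or through slow or misdirected arene attack. Fallback, setting out from 3 and coming back at 12: bought 2-bromo-5-methoxyphenol F1 is benzylated with 7 (K2CO3, DMF) to 2-(benzyloxy)-1-bromo-4-methoxybenzene F2. F2 then arylates the enolate of 3 under the palladium conditions given above to (±)-3-[2-(benzyloxy)-4-methoxyphenyl]-4-oxochroman-7-yl pivalate F3. The reduction of step 5 converts F3 into (3R,4R)-3-[2-(benzyloxy)-4-methoxyphenyl]-4-hydroxychroman-7-yl pivalate F4, and the hydrogenolysis of step 6 converts F4 into 12.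

**Step 10.** Cation 18 may lose H3 to the isoflav-3-ene, which erodes the C3 configuration, or alkylate the wrong ring. Fallback, setting out from 17 and coming back at 19: benzyl mercaptan with catalytic BF3·OEt2 at −40 °C traps the cation much faster than elimination and gives the storable (3R,4S)-4-(benzylsulfanyl)-3-[2,4-dimethoxy-3-(pivaloyloxy)phenyl]chroman-7-yl pivalate F6. F6 and 12 (2 equiv) are then coupled by thiophilic activation with AgBF4 in THF at −20 °C in the presence of 2,6-di-tert-butylpyridine. The cation is generated irreversibly without protic acid, so an alkene cannot be re-protonated, and anti attack again gives 19.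

## Further compounds

F1 | step 4 | 2-bromo-5-methoxyphenol (bought) | COc1ccc(Br)c(O)c1
F2 | step 4 | 2-(benzyloxy)-1-bromo-4-methoxybenzene | COc1ccc(Br)c(OCc2ccccc2)c1
F3 | step 4 | (±)-3-[2-(benzyloxy)-4-methoxyphenyl]-4-oxochroman-7-yl pivalate | CC(C)(C)C(=O)Oc1ccc2C(=O)C(COc2c1)c1ccc(OC)cc1OCc1ccccc1
F4 | step 4 | (3R,4R)-3-[2-(benzyloxy)-4-methoxyphenyl]-4-hydroxychroman-7-yl pivalate | CC(C)(C)C(=O)Oc1ccc2c(c1)OC[C@H]([C@H]2O)c1ccc(OC)cc1OCc1ccccc1
F5 | step 8 | 3-bromo-2,6-dimethoxyphenyl pivalate | COc1ccc(Br)c(OC)c1OC(=O)C(C)(C)C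
F6 | step 10 | (3R,4S)-4-(benzylsulfanyl)-3-[2,4-dimethoxy-3-(pivaloyloxy)phenyl]chroman-7-yl pivalate | CC(C)(C)C(=O)Oc1ccc2c(c1)OC[C@H]([C@@H]2SCc3ccccc3)c1ccc(OC)c(OC(=O)C(C)(C)C)c1OC
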